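**Plan**
- Numbering follows the cembrane skeleton: ring C1–C14, lactone unit C15–C17 on C1, C18/C19/C20 on C4/C8/C12. The enabling feature is the C4–O–C7 oxolane, whose ring arms C3 and C8 are cis and whose C4 is quaternary. Joining C3 to C8 through C2 turns it into the oxygen bridge of an 8-oxabicyclo[3.2.1]octene, the adduct of a furan (C4–C7) and a three-carbon oxyallyl unit (C3–C2–C8).
- Cuts, in retrosynthetic order: lactone C16–O(C12); C15=C17; C11–C12 (pinacol, 14-membered ring); C1–C14 (cuprate); C1–C2 (alkynylation with methyl propiolate); C8=C19; the surplus C2–C8 bond (Baeyer–Villiger); C10–C11 (Wittig); last C7–C8 and C3–C4 ([4+3]).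
- Forward: bicyclic ketone, then saturation, C11 homologation and Baeyer–Villiger/methanolysis to the cis-oxolane with two arms; C8 methylene and C2 aldehyde; γ-silyloxy enoate; C12–C14 arm; keto aldehyde; carbocycle; ε-lactone; C15 methylene; desilylation.
- Stereochemistry: C4 and C7 from the amine catalyst in the cycloaddition (the oxygen bridge enforces cis); C2 from ligand control in the alkynylation; C1 by 1,2-induction from C2 (anti cuprate addition); C11 and C12 in the titanium pinacol closure.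

Key step: step 3

Assumption: the sense of induction of the (R,R)-aminoalcohol ligand (step 12) is taken from the usual shielding models; if it proved opposite, its mirror-image form would be used with nothing else changed. The imidazolidinone enantiomer in step 3 is the one that gives the configuration drawn.

**Route**

Step 1
Reactants: 1 2-methylfuran
Product: 3 (E)-4-oxopent-2-enal, via (Z)-4-oxopent-2-enal 2 (not isolated)
Conditions: N-bromosuccinimide, NaHCO3, acetone/H2O (10:1), −15 °C; then pyridine, rt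
Reagents that add atoms: water, O
Why: Oxidative furan ring opening (bromination at C5, hydration, loss of HBr) gives the cis-enedione, which pyridine isomerises to the more stable E-enal by reversible conjugate addition; no stereocentre is formed.

Step 2
Reactants: 3 (E)-4-oxopent-2-enal
Product: 4 (E)-4-(tert-butyldimethylsilyloxy)penta-2,4-dienal
Conditions: t-BuMe2SiOTf, Et3N, CH2Cl2, 0 °C
Reagents that add atoms: tert-butyldimethylsilyl trifluoromethanesulfonate, CC(C)(C)[Si](C)(C)OS(=O)(=O)C(F)(F)F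
Why: Silyl enol ether formation by soft enolisation of the methyl ketone, the only enolisable position, gives the 2-silyloxydiene and leaves the E-enal untouched.

Step 3
Reactants: 4 (E)-4-(tert-butyldimethylsilyloxy)penta-2,4-dienal; 1 2-methylfuran
Product: 5 (1R,4S,5R)-1-methyl-4-(2-oxoethyl)-8-oxabicyclo[3.2.1]oct-6-en-3-one
Conditions: cis-5-benzyl-2-tert-butyl-3-methylimidazolidin-4-one trifluoroacetate (20 mol %, enantiomer as required for 5), 1 (5 equiv), CH2Cl2, −78 °C; then H2O
Reagents that add atoms: none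
Why: Condensation of the amine salt with 4 gives an iminium ion that is a 2-silyloxy-substituted vinylogous oxyallyl cation; its β-carbon (C8) is attacked by the unsubstituted α-carbon of 1 (C7), the silyl enol ether terminus (C3) then captures the methyl-stabilised oxocarbenium carbon (C4), and loss of the silyl group and enamine hydrolysis give ketone and aldehyde. The closest known reaction type is the imidazolidinone-catalysed asymmetric [4+3] cycloaddition of 4-silyloxypenta-2,4-dienals with 2,5-dialkylfurans, the iminium-activated form of the oxyallyl cation–furan cycloaddition. The cycloheptenone, and with it the bridged tetrahydropyranone, closes by 7-(enolendo)-exo-trig attack of the enol ether on the oxocarbenium ion in a compact (endo) arrangement, leaving the furan oxygen as the one-atom bridge. The catalyst benzyl group shields one face of the iminium β-carbon and fixes C8, the compact approach of the furan relative to C8 fixes C7, and the oxygen bridge forces C4 cis to C7, so C4 and C7 arise together in the required absolute sense while C8 is erased later. The step needs regioselectivity (C7 to C8, C4 to C3), secured by the higher nucleophilicity and lower hindrance of the unsubstituted furan α-carbon; it also needs ring closure to outrun loss of the C7 proton (Friedel–Crafts alkylation), which the intramolecular silyl enol ether, the low temperature and the weakly basic trifluoroacetate counter-ion should favour.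

Step 4
Reactants: 5 (1R,4S,5R)-1-methyl-4-(2-oxoethyl)-8-oxabicyclo[3.2.1]oct-6-en-3-one
Product: 6 (1S,4S,5R)-1-methyl-4-(2-oxoethyl)-8-oxabicyclo[3.2.1]octan-3-one
Conditions: H2 (1 atm), Pd/C (5%), EtOAc, rt
Reagents that add atoms: none
Why: Heterogeneous catalytic hydrogenation saturates the strained cis-disubstituted C5=C6 alkene far faster than it reduces ketone or aldehyde, and C4 and C7 are not touched.

Step 5
Reactants: 6 (1S,4S,5R)-1-methyl-4-(2-oxoethyl)-8-oxabicyclo[3.2.1]octan-3-one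
Product: 7 (1S,4S,5R)-4-(3-methoxyprop-2-en-1-yl)-1-methyl-8-oxabicyclo[3.2.1]octan-3-one (E/Z mixture)
Conditions: Ph3P(CH2OMe)Cl, KN(SiMe3)2, THF, −78 °C → 0 °C
Reagents that add atoms: (methoxymethyl)triphenylphosphonium chloride, COC[P+](c1ccccc1)(c1ccccc1)c1ccccc1.[Cl-]
Why: Wittig olefination with the methoxymethylene ylide is much faster at the unhindered aldehyde than at the α-branched bicyclic ketone at low temperature and adds C11 as an enol ether whose geometry is irrelevant.

Step 6
Reactants: 7 (1S,4S,5R)-4-(3-methoxyprop-2-en-1-yl)-1-methyl-8-oxabicyclo[3.2.1]octan-3-one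
Product: 8 (1S,4S,5R)-4-(3,3-dimethoxypropyl)-1-methyl-8-oxabicyclo[3.2.1]octan-3-one
Conditions: MeOH, pyridinium p-toluenesulfonate (cat.), rt
Reagents that add atoms: methanol, CO
Why: Acid-catalysed addition of methanol to the enol ether (acetal formation via the oxocarbenium ion) masks the C11 aldehyde, while the hindered ketone does not ketalise without a dehydrating agent.

Step 7
Reactants: 8 (1S,4S,5R)-4-(3,3-dimethoxypropyl)-1-methyl-8-oxabicyclo[3.2.1]octan-3-one
Product: 9 (1R,2S,6S)-2-(3,3-dimethoxypropyl)-6-methyl-3,9-dioxabicyclo[4.2.1]nonan-4-one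
Conditions: m-chloroperoxybenzoic acid, NaHCO3, CH2Cl2, rt
Reagents that add atoms: m-chloroperoxybenzoic acid, OOC(=O)c1cccc(Cl)c1
Why: Baeyer–Villiger oxidation with migration of the more substituted carbon C8 (secondary over primary C3, with retention) inserts oxygen into the surplus C2–C8 bond.

Step 8
Reactants: 9 (1R,2S,6S)-2-(3,3-dimethoxypropyl)-6-methyl-3,9-dioxabicyclo[4.2.1]nonan-4-one
Product: 10 methyl 2-[(2S,5R)-5-[(1S)-1-hydroxy-4,4-dimethoxybutyl]-2-methyloxolan-2-yl]acetate
Conditions: K2CO3 (cat.), MeOH, 0 °C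
Reagents that add atoms: methanol, CO
Why: Base-catalysed transesterification (methanolysis) opens the strained ε-lactone to the C2 methyl ester and the free C8 carbinol, unveiling the cis-2,5-disubstituted oxolane with two differentiated arms.

Step 9
Reactants: 10 methyl 2-[(2S,5R)-5-[(1S)-1-hydroxy-4,4-dimethoxybutyl]-2-methyloxolan-2-yl]acetate
Product: 11 methyl 2-[(2S,5R)-5-(4,4-dimethoxybutanoyl)-2-methyloxolan-2-yl]acetate
Conditions: Dess–Martin periodinane, pyridine, CH2Cl2, 0 °C → rt
Reagents that add atoms: none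
Why: Dess–Martin oxidation converts the secondary C8 alcohol into the ketone under buffered, non-epimerising conditions, erasing the C8 stereocentre and sparing the acetal and C7.

Step 10
Reactants: 11 methyl 2-[(2S,5R)-5-(4,4-dimethoxybutanoyl)-2-methyloxolan-2-yl]acetate
Product: 12 methyl 2-[(2S,5R)-5-(5,5-dimethoxypent-1-en-2-yl)-2-methyloxolan-2-yl]acetate
Conditions: Zn, CH2Br2, TiCl4, THF/CH2Cl2, 0 °C → rt
Reagents that add atoms: dibromomethane, BrCBr
Why: Takai–Lombardo methylenation, a non-basic zinc–titanium methylene transfer, converts the α-alkoxy ketone into the C8=C19 alkene without epimerising C7 and without touching the ester.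

Step 11
Reactants: 12 methyl 2-[(2S,5R)-5-(5,5-dimethoxypent-1-en-2-yl)-2-methyloxolan-2-yl]acetate
Product: 13 2-[(2S,5R)-5-(5,5-dimethoxypent-1-en-2-yl)-2-methyloxolan-2-yl]acetaldehyde
Conditions: i-Bu2AlH, CH2Cl2, −78 °C; aq. potassium sodium tartrate
Reagents that add atoms: none
Why: Partial hydride reduction of the ester stops at the aluminium hemiacetal, stabilised at −78 °C by chelation to the C4 ether oxygen, which releases the C2 aldehyde on work-up.

Step 12
Reactants: 13 2-[(2S,5R)-5-(5,5-dimethoxypent-1-en-2-yl)-2-methyloxolan-2-yl]acetaldehyde; 14 methyl propiolate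
Product: 15 methyl (4S)-5-[(2S,5R)-5-(5,5-dimethoxypent-1-en-2-yl)-2-methyloxolan-2-yl]-4-hydroxypent-2-ynoate
Conditions: 14 (3 equiv), Me2Zn, 2,6-bis{[(R)-2-(hydroxydiphenylmethyl)pyrrolidin-1-yl]methyl}-4-methylphenol (20 mol %), Ph3P=O (40 mol %), toluene, 4 °C
Reagents that add atoms: none
Why: Catalytic asymmetric alkynylation of an aldehyde: the dinuclear zinc–aminoalcohol complex binds the aldehyde and the zinc acetylide of 14 and delivers the alkynyl group to one aldehyde face, setting C2 (S) by ligand control and adding C1, C15 and C16.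

Step 13
Reactants: 15 methyl (4S)-5-[(2S,5R)-5-(5,5-dimethoxypent-1-en-2-yl)-2-methyloxolan-2-yl]-4-hydroxypent-2-ynoate
Product: 16 methyl (2E,4S)-5-[(2S,5R)-5-(5,5-dimethoxypent-1-en-2-yl)-2-methyloxolan-2-yl]-4-hydroxypent-2-enoate
Conditions: NaAlH2(OCH2CH2OMe)2, THF, −72 °C
Reagents that add atoms: none
Why: Hydroxyl-directed trans-hydroalumination of the propargylic alkoxide (intramolecular hydride delivery, then protonolysis) gives the E-enoate, the ester being reduced much more slowly at this temperature.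

Step 14
Reactants: 16 methyl (2E,4S)-5-[(2S,5R)-5-(5,5-dimethoxypent-1-en-2-yl)-2-methyloxolan-2-yl]-4-hydroxypent-2-enoate
Product: 17 methyl (2E,4S)-4-(tert-butyldimethylsilyloxy)-5-[(2S,5R)-5-(5,5-dimethoxypent-1-en-2-yl)-2-methyloxolan-2-yl]pent-2-enoate
Conditions: t-BuMe2SiCl, imidazole, DMF, rt
Reagents that add atoms: tert-butyldimethylsilyl chloride, CC(C)(C)[Si](C)(C)Cl
Why: Silyl ether formation on the secondary alcohol under non-basic conditions gives the γ-silyloxy enoate needed for 1,2-induction and leaves C2 unchanged.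

Step 15
Reactants: 17 methyl (2E,4S)-4-(tert-butyldimethylsilyloxy)-5-[(2S,5R)-5-(5,5-dimethoxypent-1-en-2-yl)-2-methyloxolan-2-yl]pent-2-enoate; 18 2-(2-bromoethyl)-2-methyl-1,3-dioxolane
Product: 22 methyl (3R,4S)-4-(tert-butyldimethylsilyloxy)-5-[(2S,5R)-5-(5,5-dimethoxypent-1-en-2-yl)-2-methyloxolan-2-yl]-3-[2-(2-methyl-1,3-dioxolan-2-yl)ethyl]pentanoate, via Grignard reagent 19 (not isolated), via magnesium cuprate 20 (not isolated), via silyl ketene acetal 21 (not isolated)
Conditions: 18 (2.4 equiv), Mg, THF; CuBr·SMe2 (1.2 equiv), THF, −40 °C; then 17, Me3SiCl, −78 °C; aq. NH4Cl/NH3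
Reagents that add atoms: none
Why: Cuprate conjugate addition accelerated by Me3SiCl takes place on the enoate face anti to the γ-silyloxy group (modified Felkin–Anh arrangement with the C–O bond perpendicular to the π-system), so C1 is formed R, anti to the C2 oxygen, with the C12–C14 arm attached.

Step 16
Reactants: 22 methyl (3R,4S)-4-(tert-butyldimethylsilyloxy)-5-[(2S,5R)-5-(5,5-dimethoxypent-1-en-2-yl)-2-methyloxolan-2-yl]-3-[2-(2-methyl-1,3-dioxolan-2-yl)ethyl]pentanoate
Product: 23 methyl (3R,4S)-4-(tert-butyldimethylsilyloxy)-5-[(2S,5R)-2-methyl-5-(5-oxopent-1-en-2-yl)oxolan-2-yl]-3-(3-oxobutyl)pentanoate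
Conditions: pyridinium p-toluenesulfonate, acetone/H2O (10:1), 55 °C
Reagents that add atoms: water, O
Why: Mild acid-catalysed acetal hydrolysis frees the C11 aldehyde and the C12 methyl ketone together, the secondary silyl ether, ester and 1,1-disubstituted alkene being stable to this weak acid.

Step 17
Reactants: 23 methyl (3R,4S)-4-(tert-butyldimethylsilyloxy)-5-[(2S,5R)-2-methyl-5-(5-oxopent-1-en-2-yl)oxolan-2-yl]-3-(3-oxobutyl)pentanoate
Product: 24 methyl [(1R,2S,4S,7R,11S,12S)-2-(tert-butyldimethylsilyloxy)-11,12-dihydroxy-4,12-dimethyl-8-methylidene-4,7-epoxycyclotetradecyl]acetate (cembrane ring numbering)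
Conditions: TiCl3(DME)1.5, Zn–Cu, DME, 25 °C, slow addition of 23 (high dilution); aq. K2CO3
Reagents that add atoms: none
Why: Intramolecular McMurry-type pinacol coupling: low-valent titanium couples the two carbonyls on the metal, the titanium-bridged diolate with ring bonds C10–C11 and C12–C13 antiperiplanar should give the threo (11,12-syn) diol, and the 11S,12S facial sense is expected from the macrocyclic conformation imposed by the cis-oxolane and the C1/C2 substituents.

Step 18
Reactants: 24 methyl [(1R,2S,4S,7R,11S,12S)-2-(tert-butyldimethylsilyloxy)-11,12-dihydroxy-4,12-dimethyl-8-methylidene-4,7-epoxycyclotetradecyl]acetate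
Product: 25 methyl [(1R,2S,4S,7R,11S,12S)-2-(tert-butyldimethylsilyloxy)-12-hydroxy-4,12-dimethyl-8-methylidene-11-(triethylsilyloxy)-4,7-epoxycyclotetradecyl]acetate
Conditions: Et3SiCl, imidazole, DMF, 0 °C
Reagents that add atoms: chlorotriethylsilane, CC[Si](CC)(CC)Cl
Why: Silyl ether formation is selective for the secondary C11 hydroxyl over the inert tertiary C12 hydroxyl, which blocks eight-membered lactonisation and later alkoxide-mediated acyl migration.

Step 19
Reactants: 25 methyl [(1R,2S,4S,7R,11S,12S)-2-(tert-butyldimethylsilyloxy)-12-hydroxy-4,12-dimethyl-8-methylidene-11-(triethylsilyloxy)-4,7-epoxycyclotetradecyl]acetate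
Product: 26 [(1R,2S,4S,7R,11S,12S)-2-(tert-butyldimethylsilyloxy)-12-hydroxy-4,12-dimethyl-8-methylidene-11-(triethylsilyloxy)-4,7-epoxycyclotetradecyl]acetic acid
Conditions: Me3SnOH, ClCH2CH2Cl, 80 °C; 0.01 M aq. HCl wash
Reagents that add atoms: trimethyltin hydroxide, C[Sn](C)(C)O
Why: Near-neutral ester hydrolysis with the tin hydroxide cleaves the methyl ester without loss of the silyl ethers or epimerisation at C1.

Step 20
Reactants: 26 [(1R,2S,4S,7R,11S,12S)-2-(tert-butyldimethylsilyloxy)-12-hydroxy-4,12-dimethyl-8-methylidene-11-(triethylsilyloxy)-4,7-epoxycyclotetradecyl]acetic acid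
Product: 28 (1R,2S,4S,7R,11S,12S)-2-(tert-butyldimethylsilyloxy)-11-(triethylsilyloxy)-4,7-epoxycembr-8(19)-en-16,12-olide, via mixed anhydride 27 (not isolated)
Conditions: 2,4,6-trichlorobenzoyl chloride, Et3N, THF, rt; then 4-(dimethylamino)pyridine, toluene, 80 °C (high dilution)
Reagents that add atoms: none
Why: Yamaguchi lactonisation: the mixed anhydride is turned by the aminopyridine into an acylpyridinium ion that acylates the only free hydroxyl, the tertiary C12 alcohol held close by the macrocycle, closing the seven-membered lactone with retention at C12.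

Step 21
Reactants: 28 (1R,2S,4S,7R,11S,12S)-2-(tert-butyldimethylsilyloxy)-11-(triethylsilyloxy)-4,7-epoxycembr-8(19)-en-16,12-olide
Product: 31 (1R,2S,4S,7R,11S,12S)-2-(tert-butyldimethylsilyloxy)-11-(triethylsilyloxy)-4,7-epoxycembra-8(19),15(17)-dien-16,12-olide, via Mannich base 29 (not isolated), via ammonium iodide 30 (not isolated)
Conditions: LiN(i-Pr)2, THF, −78 °C; CH2=NMe2+ I−, −78 °C → rt; MeI, MeOH, rt; NaHCO3 (aq.), CH2Cl2, rt
Reagents that add atoms: dimethyl(methylidene)ammonium iodide, C=[N+](C)C.[I-]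
Why: α-Methylenation by a Mannich reaction of the lithium lactone enolate (C15 is the only enolisable position), followed by quaternisation and E1cB loss of trimethylamine; the transient C15 centre is destroyed and no β-leaving group is present.

Step 22
Reactants: 31 (1R,2S,4S,7R,11S,12S)-2-(tert-butyldimethylsilyloxy)-11-(triethylsilyloxy)-4,7-epoxycembra-8(19),15(17)-dien-16,12-olide
Product: 32 (1R,2S,4S,7R,11S,12S)-2,11-dihydroxy-4,7-epoxycembra-8(19),15(17)-dien-16,12-olide (CNP0289823.1)
Conditions: HF·pyridine, pyridine, THF, 0 °C → rt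
Reagents that add atoms: none
Why: Fluoride-mediated desilylation under buffered, weakly acidic conditions removes both silyl ethers without conjugate addition to the α-methylene lactone or acyl migration to the freed hydroxyls.

**Compound list**

1 | 2-methylfuran | Cc1ccco1 | starting material
2 | (Z)-4-oxopent-2-enal | CC(=O)/C=C\C=O | intermediate (not isolated)
3 | (E)-4-oxopent-2-enal | CC(=O)/C=C/C=O | intermediate
4 | (E)-4-(tert-butyldimethylsilyloxy)penta-2,4-dienal | C=C(O[Si](C)(C)C(C)(C)C)/C=C/C=O | intermediate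
5 | (1R,4S,5R)-1-methyl-4-(2-oxoethyl)-8-oxabicyclo[3.2.1]oct-6-en-3-one (C8 as the compact adduct; inconsequential) | O=C1C[C@]2(C)C=C[C@@H](O2)[C@@H]1CC=O | intermediate
6 | (1S,4S,5R)-1-methyl-4-(2-oxoethyl)-8-oxabicyclo[3.2.1]octan-3-one | O=C1C[C@]2(C)CC[C@@H](O2)[C@@H]1CC=O | intermediate
7 | (1S,4S,5R)-4-(3-methoxyprop-2-en-1-yl)-1-methyl-8-oxabicyclo[3.2.1]octan-3-one (E/Z mixture) | O=C1C[C@]2(C)CC[C@@H](O2)[C@@H]1CC=COC | intermediate
8 | (1S,4S,5R)-4-(3,3-dimethoxypropyl)-1-methyl-8-oxabicyclo[3.2.1]octan-3-one | O=C1C[C@]2(C)CC[C@@H](O2)[C@@H]1CCC(OC)OC | intermediate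
9 | (1R,2S,6S)-2-(3,3-dimethoxypropyl)-6-methyl-3,9-dioxabicyclo[4.2.1]nonan-4-one | O=C1C[C@]2(C)CC[C@@H](O2)[C@H](CCC(OC)OC)O1 | intermediate
10 | methyl 2-[(2S,5R)-5-[(1S)-1-hydroxy-4,4-dimethoxybutyl]-2-methyloxolan-2-yl]acetate | COC(=O)C[C@]1(C)CC[C@@H](O1)[C@@H](O)CCC(OC)OC | intermediate
11 | methyl 2-[(2S,5R)-5-(4,4-dimethoxybutanoyl)-2-methyloxolan-2-yl]acetate | COC(=O)C[C@]1(C)CC[C@@H](O1)C(=O)CCC(OC)OC | intermediate
12 | methyl 2-[(2S,5R)-5-(5,5-dimethoxypent-1-en-2-yl)-2-methyloxolan-2-yl]acetate | COC(=O)C[C@]1(C)CC[C@@H](O1)C(=C)CCC(OC)OC | intermediate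
13 | 2-[(2S,5R)-5-(5,5-dimethoxypent-1-en-2-yl)-2-methyloxolan-2-yl]acetaldehyde | O=CC[C@]1(C)CC[C@@H](O1)C(=C)CCC(OC)OC | intermediate
14 | methyl propiolate | COC(=O)C#C | starting material
15 | methyl (4S)-5-[(2S,5R)-5-(5,5-dimethoxypent-1-en-2-yl)-2-methyloxolan-2-yl]-4-hydroxypent-2-ynoate | COC(=O)C#C[C@@H](O)C[C@]1(C)CC[C@@H](O1)C(=C)CCC(OC)OC | intermediate
16 | methyl (2E,4S)-5-[(2S,5R)-5-(5,5-dimethoxypent-1-en-2-yl)-2-methyloxolan-2-yl]-4-hydroxypent-2-enoate | COC(=O)/C=C/[C@@H](O)C[C@]1(C)CC[C@@H](O1)C(=C)CCC(OC)OC | intermediate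
17 | methyl (2E,4S)-4-(tert-butyldimethylsilyloxy)-5-[(2S,5R)-5-(5,5-dimethoxypent-1-en-2-yl)-2-methyloxolan-2-yl]pent-2-enoate | COC(=O)/C=C/[C@@H](O[Si](C)(C)C(C)(C)C)C[C@]1(C)CC[C@@H](O1)C(=C)CCC(OC)OC | intermediate
18 | 2-(2-bromoethyl)-2-methyl-1,3-dioxolane | CC1(CCBr)OCCO1 | starting material
19 | [2-(2-methyl-1,3-dioxolan-2-yl)ethyl]magnesium bromide | CC1(CC[Mg]Br)OCCO1 | intermediate (not isolated)
20 | bromomagnesium bis[2-(2-methyl-1,3-dioxolan-2-yl)ethyl]cuprate | CC1(CC[Cu-]CCC2(C)OCCO2)OCCO1.[Mg+]Br | intermediate (not isolated)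
21 | trimethylsilyl ketene acetal of 22 (C1 R, C2 S; ketene acetal geometry open) | COC(O[Si](C)(C)C)=C[C@@H](CCC1(C)OCCO1)[C@@H](O[Si](C)(C)C(C)(C)C)C[C@]1(C)CC[C@@H](O1)C(=C)CCC(OC)OC | intermediate (not isolated)
22 | methyl (3R,4S)-4-(tert-butyldimethylsilyloxy)-5-[(2S,5R)-5-(5,5-dimethoxypent-1-en-2-yl)-2-methyloxolan-2-yl]-3-[2-(2-methyl-1,3-dioxolan-2-yl)ethyl]pentanoate | COC(=O)C[C@@H](CCC1(C)OCCO1)[C@@H](O[Si](C)(C)C(C)(C)C)C[C@]1(C)CC[C@@H](O1)C(=C)CCC(OC)OC | intermediate
23 | methyl (3R,4S)-4-(tert-butyldimethylsilyloxy)-5-[(2S,5R)-2-methyl-5-(5-oxopent-1-en-2-yl)oxolan-2-yl]-3-(3-oxobutyl)pentanoate | COC(=O)C[C@@H](CCC(C)=O)[C@@H](O[Si](C)(C)C(C)(C)C)C[C@]1(C)CC[C@@H](O1)C(=C)CCC=O | intermediate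
24 | methyl [(1R,2S,4S,7R,11S,12S)-2-(tert-butyldimethylsilyloxy)-11,12-dihydroxy-4,12-dimethyl-8-methylidene-4,7-epoxycyclotetradecyl]acetate | COC(=O)C[C@@H]1[C@@H](O[Si](C)(C)C(C)(C)C)C[C@]2(C)CC[C@@H](O2)C(=C)CC[C@H](O)[C@@](C)(O)CC1 | intermediate
25 | methyl [(1R,2S,4S,7R,11S,12S)-2-(tert-butyldimethylsilyloxy)-12-hydroxy-4,12-dimethyl-8-methylidene-11-(triethylsilyloxy)-4,7-epoxycyclotetradecyl]acetate | COC(=O)C[C@@H]1[C@@H](O[Si](C)(C)C(C)(C)C)C[C@]2(C)CC[C@@H](O2)C(=C)CC[C@H](O[Si](CC)(CC)CC)[C@@](C)(O)CC1 | intermediate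
26 | [(1R,2S,4S,7R,11S,12S)-2-(tert-butyldimethylsilyloxy)-12-hydroxy-4,12-dimethyl-8-methylidene-11-(triethylsilyloxy)-4,7-epoxycyclotetradecyl]acetic acid | OC(=O)C[C@@H]1[C@@H](O[Si](C)(C)C(C)(C)C)C[C@]2(C)CC[C@@H](O2)C(=C)CC[C@H](O[Si](CC)(CC)CC)[C@@](C)(O)CC1 | intermediate
27 | mixed anhydride of 26 with 2,4,6-trichlorobenzoic acid | O=C(OC(=O)c1c(Cl)cc(Cl)cc1Cl)C[C@@H]1[C@@H](O[Si](C)(C)C(C)(C)C)C[C@]2(C)CC[C@@H](O2)C(=C)CC[C@H](O[Si](CC)(CC)CC)[C@@](C)(O)CC1 | intermediate (not isolated)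
28 | (1R,2S,4S,7R,11S,12S)-2-(tert-butyldimethylsilyloxy)-11-(triethylsilyloxy)-4,7-epoxycembr-8(19)-en-16,12-olide (C15 is CH2) | C1C(=O)O[C@@]2(C)CC[C@H]1[C@@H](O[Si](C)(C)C(C)(C)C)C[C@]1(C)CC[C@@H](O1)C(=C)CC[C@@H]2O[Si](CC)(CC)CC | intermediate
29 | 15-[(dimethylamino)methyl] derivative of 28 (C15 epimers) | CN(C)CC1C(=O)O[C@@]2(C)CC[C@H]1[C@@H](O[Si](C)(C)C(C)(C)C)C[C@]1(C)CC[C@@H](O1)C(=C)CC[C@@H]2O[Si](CC)(CC)CC | intermediate (not isolated)
30 | trimethylammonium iodide from 29 | C[N+](C)(C)CC1C(=O)O[C@@]2(C)CC[C@H]1[C@@H](O[Si](C)(C)C(C)(C)C)C[C@]1(C)CC[C@@H](O1)C(=C)CC[C@@H]2O[Si](CC)(CC)CC.[I-] | intermediate (not isolated)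
31 | (1R,2S,4S,7R,11S,12S)-2-(tert-butyldimethylsilyloxy)-11-(triethylsilyloxy)-4,7-epoxycembra-8(19),15(17)-dien-16,12-olide | C=C1C(=O)O[C@@]2(C)CC[C@H]1[C@@H](O[Si](C)(C)C(C)(C)C)C[C@]1(C)CC[C@@H](O1)C(=C)CC[C@@H]2O[Si](CC)(CC)CC | intermediate
32 | (1R,2S,4S,7R,11S,12S)-2,11-dihydroxy-4,7-epoxycembra-8(19),15(17)-dien-16,12-olide (CNP0289823.1) | C=C1C(=O)O[C@@]2(C)CC[C@H]1[C@@H](O)C[C@]1(C)CC[C@@H](O1)C(=C)CC[C@@H]2O | target

**Count and risks**

Total step count: 22. Longest linear sequence: 22 steps (1 to 32; 14 and 18 enter as purchased building blocks).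

Steps most likely to fail:

1. Step 3. Once the C7–C8 bond has formed, loss of the C7 proton with rearomatisation (Friedel–Crafts alkylation of the furan) may outrun closure of the C3–C4 bond, and attack through the methyl-bearing furan carbon may erode regioselectivity. Fallback: it sets out from 1 and returns at 11. The core is made by an auxiliary-controlled oxyallyl cation [4+3] cycloaddition: 1 reacts with the triethylsilyl enol ether of the mixed methyl (S)-1-phenylethyl acetal of pyruvaldehyde (Me3SiOTf cat., CH2Cl2, −95 °C; the auxiliary antipode chosen to give the bridgeheads of 5). On steric grounds this should give (1R,5R)-1-methyl-4-[(S)-1-phenylethoxy]-8-oxabicyclo[3.2.1]oct-6-en-3-one F1, with the alkoxy-bearing carbon (C8) next to the hydrogen-bearing bridgehead. H2 over Pd/C saturates C5=C6 and hydrogenolyses the benzylic ether to give (1S,5R)-4-hydroxy-1-methyl-8-oxabicyclo[3.2.1]octan-3-one F2. Pb(OAc)4 in MeOH/benzene then cleaves the C2–C8 bond of this α-ketol to methyl 2-[(2S,5R)-5-formyl-2-methyloxolan-2-yl]acetate F3. Addition of (3,3-dimethoxypropyl)magnesium bromide to the aldehyde (THF, −78 °C) gives methyl 2-[(2S,5R)-5-(1-hydroxy-4,4-dimethoxybutyl)-2-methyloxolan-2-yl]acetate F4 as both C8 epimers, which the oxidation of step 9 converges on 11.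

2. Step 17. The ketyl may add to the wrong face of the ketone (or with poor threo preference), and intermolecular coupling may compete at practical dilution. Fallback: it sets out from 23 and returns at 28, replacing stereocontrol in the coupling by stereocorrection. The coupling is run as before and the 11R,12R threo diol, methyl [(1R,2S,4S,7R,11R,12R)-2-(tert-butyldimethylsilyloxy)-11,12-dihydroxy-4,12-dimethyl-8-methylidene-4,7-epoxycyclotetradecyl]acetate F5, is carried on instead of being discarded. Selective mesylation of its secondary hydroxyl (MeSO2Cl, Et3N, CH2Cl2, 0 °C) gives the 11-methanesulfonate F6, and K2CO3 in MeOH closes the (11S,12R)-11,12-epoxide methyl ester F7 with inversion at C11. Me3SnOH liberates the (11S,12R)-epoxy acid F8, and camphor-10-sulfonic acid (cat., CH2Cl2) induces 7-exo opening of the epoxide at the tertiary carbon by the carboxyl group with inversion at C12. This gives (1R,2S,4S,7R,11S,12S)-2-(tert-butyldimethylsilyloxy)-11-hydroxy-4,7-epoxycembr-8(19)-en-16,12-olide F9, which silylation as in step 18 turns into 28, so that both threo diols converge.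

3. Step 20. Acylation of the hindered tertiary C12 hydroxyl may be too slow, so that intermolecular esterification (oligomers) or decomposition of the activated acid takes over. Fallback: it sets out from 25 and returns at 28, forming the lactone at the lactol oxidation level instead of by acyl substitution. LiBH4 (THF, 0 °C → rt) reduces the ester of 25 to (1R,2S,4S,7R,11S,12S)-2-(tert-butyldimethylsilyloxy)-1-(2-hydroxyethyl)-4,12-dimethyl-8-methylidene-11-(triethylsilyloxy)-4,7-epoxycyclotetradecan-12-ol F10. Oxidation with 2,2,6,6-tetramethylpiperidin-1-oxyl (cat.) and PhI(OAc)2 (CH2Cl2, rt) takes the primary alcohol to the aldehyde, which is trapped by the tertiary hydroxyl as the seven-membered lactol F11 and oxidised on to 28.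

**Further compounds**

F1 | step 3 | (1R,5R)-1-methyl-4-[(S)-1-phenylethoxy]-8-oxabicyclo[3.2.1]oct-6-en-3-one (ether-bearing ring carbon unassigned) | O=C1C[C@]2(C)C=C[C@@H](O2)C1O[C@@H](C)c1ccccc1
F2 | step 3 | (1S,5R)-4-hydroxy-1-methyl-8-oxabicyclo[3.2.1]octan-3-one (carbinol carbon unassigned) | O=C1C[C@]2(C)CC[C@@H](O2)C1O
F3 | step 3 | methyl 2-[(2S,5R)-5-formyl-2-methyloxolan-2-yl]acetate | COC(=O)C[C@]1(C)CC[C@@H](O1)C=O
F4 | step 3 | methyl 2-[(2S,5R)-5-(1-hydroxy-4,4-dimethoxybutyl)-2-methyloxolan-2-yl]acetate (both carbinol epimers) | COC(=O)C[C@]1(C)CC[C@@H](O1)C(O)CCC(OC)OC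
F5 | step 17 | methyl [(1R,2S,4S,7R,11R,12R)-2-(tert-butyldimethylsilyloxy)-11,12-dihydroxy-4,12-dimethyl-8-methylidene-4,7-epoxycyclotetradecyl]acetate | COC(=O)C[C@@H]1[C@@H](O[Si](C)(C)C(C)(C)C)C[C@]2(C)CC[C@@H](O2)C(=C)CC[C@@H](O)[C@](C)(O)CC1
F6 | step 17 | 11-methanesulfonate of F5 | COC(=O)C[C@@H]1[C@@H](O[Si](C)(C)C(C)(C)C)C[C@]2(C)CC[C@@H](O2)C(=C)CC[C@@H](OS(C)(=O)=O)[C@](C)(O)CC1
F7 | step 17 | methyl [(1R,2S,4S,7R,11S,12R)-2-(tert-butyldimethylsilyloxy)-4,12-dimethyl-8-methylidene-4,7:11,12-diepoxycyclotetradecyl]acetate | COC(=O)C[C@@H]1[C@@H](O[Si](C)(C)C(C)(C)C)C[C@]2(C)CC[C@@H](O2)C(=C)CC[C@@H]3O[C@]3(C)CC1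
F8 | step 17 | [(1R,2S,4S,7R,11S,12R)-2-(tert-butyldimethylsilyloxy)-4,12-dimethyl-8-methylidene-4,7:11,12-diepoxycyclotetradecyl]acetic acid | OC(=O)C[C@@H]1[C@@H](O[Si](C)(C)C(C)(C)C)C[C@]2(C)CC[C@@H](O2)C(=C)CC[C@@H]3O[C@]3(C)CC1
F9 | step 17 | (1R,2S,4S,7R,11S,12S)-2-(tert-butyldimethylsilyloxy)-11-hydroxy-4,7-epoxycembr-8(19)-en-16,12-olide | C1C(=O)O[C@@]2(C)CC[C@H]1[C@@H](O[Si](C)(C)C(C)(C)C)C[C@]1(C)CC[C@@H](O1)C(=C)CC[C@@H]2O
F10 | step 20 | (1R,2S,4S,7R,11S,12S)-2-(tert-butyldimethylsilyloxy)-1-(2-hydroxyethyl)-4,12-dimethyl-8-methylidene-11-(triethylsilyloxy)-4,7-epoxycyclotetradecan-12-ol | OCC[C@@H]1[C@@H](O[Si](C)(C)C(C)(C)C)C[C@]2(C)CC[C@@H](O2)C(=C)CC[C@H](O[Si](CC)(CC)CC)[C@@](C)(O)CC1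
F11 | step 20 | lactol of 28 (C16 hemiacetal, both epimers) | C1C(O)O[C@@]2(C)CC[C@H]1[C@@H](O[Si](C)(C)C(C)(C)C)C[C@]1(C)CC[C@@H](O1)C(=C)CC[C@@H]2O[Si](CC)(CC)CC
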